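**Assumption:** all numbered starting materials (1, 2, 4, 6, 7, 13, 14, 16) are taken as catalogue chemicals. Lignan locants are used: C7' is benzodioxine C3 (the aryl-bearing carbon) and C8' is benzodioxine C2 (the CH2OH-bearing carbon). The target is (7'R,8'R), the trans isomer.

## Retrosynthetic overview
- The last step is global desilylation. The E-stilbene comes from a Heck coupling of a 6-bromo-1,4-benzodioxane with 3,5-bis(silyloxy)styrene, so the resorcinol ring arrives intact.
- The 1,4-dioxane is the only ring formed. It is closed by Cu-catalysed intramolecular aryl C–O coupling of the C7'-OH onto an ortho C–I bond, with retention, and the para C–Br is saved for the Heck coupling.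
- The acyclic threo 8'-O-aryl ether carries both stereocentres and the ring regiochemistry. It comes from an Evans syn aldol of a (4-bromo-2-iodophenoxy)acetyl oxazolidinone with O-TIPS syringaldehyde, followed by borohydride removal of the auxiliary.
- A threo precursor with both C–O bonds retained gives the trans-(R,R) ring.

## Route

**Step 1**
Reactants: 1, 4-bromo-2-iodophenol; 2, bromoacetic acid
Product: 3, 2-(4-bromo-2-iodophenoxy)acetic acid
Conditions: NaH (2.2 equiv), THF, 0 → 65 °C; aq HCl work-up
Reagents that add atoms: bromoacetic acid, OC(=O)CBr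
Why: This is a Williamson ether synthesis that leaves both aryl halides untouched, and it fixes the oxygen para to Br as the one that will sit on C8'.

**Step 2**
Reactants: 3; 4, (S)-4-benzyl-1,3-oxazolidin-2-one
Product: 5, (S)-4-benzyl-3-[(4-bromo-2-iodophenoxy)acetyl]oxazolidin-2-one
Conditions: PivCl, Et3N, THF, –20 °C; then 4, LiCl, –20 °C → rt
Reagents that add atoms: (S)-4-benzyl-2-oxazolidinone, O=C1N[C@@H](Cc2ccccc2)CO1
Why: This is a LiCl-promoted N-acylation through the mixed pivalic anhydride, and it does not touch the auxiliary stereocentre.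

**Step 3**
Reactants: 6, syringaldehyde; 7, TIPSCl
Product: 8, 3,5-dimethoxy-4-(triisopropylsilyloxy)benzaldehyde
Conditions: TIPSCl, imidazole, DMAP (cat.), DMF, 40 °C
Reagents that add atoms: TIPSCl, CC(C)[Si](Cl)(C(C)C)C(C)C
Why: This is a phenol silylation, with TIPS chosen because it survives Cs2CO3 at 110 °C and comes off with fluoride at the end.

**Step 4**
Reactants: 5; 8
Product: 9, (S)-4-benzyl-3-[(2S,3R)-2-(4-bromo-2-iodophenoxy)-3-hydroxy-3-(3,5-dimethoxy-4-TIPSO-phenyl)propanoyl]oxazolidin-2-one
Conditions: Bu2BOTf, Et3N, CH2Cl2, –78 → 0 °C; 8, –78 → 0 °C; pH 7 buffer, MeOH, H2O2, 0 °C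
Reagents that add atoms: none beyond reactants 5 and 8
Why: This is an Evans syn aldol in which the Z-boron enolate reacts through a Zimmerman–Traxler transition state on the face away from the benzyl group, setting C8' and C7' together as the syn (threo) pair; minor diastereomers are removed by chromatography.

**Step 5**
Reactants: 9
Product: 10, (1R,2R)-2-(4-bromo-2-iodophenoxy)-1-(3,5-dimethoxy-4-TIPSO-phenyl)propane-1,3-diol (auxiliary 4 is recovered)
Conditions: NaBH4, THF/H2O (4:1), 0 °C → rt
Reagents that add atoms: none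
Why: This is a reductive cleavage of the imide with no bond to either stereocentre broken, so the C8' descriptor changes from S to R only because C=O becomes CH2OH in the CIP ranking.

**Step 6**
Reactants: 10; 7, TIPSCl
Product: 11, (1R,2R)-2-(4-bromo-2-iodophenoxy)-1-(3,5-dimethoxy-4-TIPSO-phenyl)-3-(triisopropylsilyloxy)propan-1-ol
Conditions: TIPSCl (1.1 equiv), imidazole, CH2Cl2, 0 °C
Reagents that add atoms: TIPSCl, CC(C)[Si](Cl)(C(C)C)C(C)C
Why: This is a sterically controlled silylation of the primary OH, which is needed because a free primary OH would also close a six-membered ring in Step 7, and TIPS resists O→O migration.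

**Step 7**
Reactants: 11
Product: 12, (2R,3R)-6-bromo-3-(3,5-dimethoxy-4-TIPSO-phenyl)-2-[(triisopropylsilyloxy)methyl]-2,3-dihydro-1,4-benzodioxine
Conditions: CuI (10 mol %), 3,4,7,8-Me4-1,10-phenanthroline (20 mol %), Cs2CO3, 4 Å MS, PhMe, 110 °C
Reagents that add atoms: none
Why: This is an intramolecular Ullmann-type C–O coupling at C–I in preference to C–Br, and because the C7'–O bond is never broken the configuration is retained, so threo 11 gives only the trans-(2R,3R) ring.

**Step 8**
Reactants: 13, 3,5-dihydroxybenzaldehyde; 14, TBSCl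
Product: 15, 3,5-bis(tert-butyldimethylsilyloxy)benzaldehyde
Conditions: TBSCl (2.3 equiv), imidazole, DMF, rt
Reagents that add atoms: TBSCl, CC(C)(C)[Si](C)(C)Cl
Why: This is a routine double phenol silylation.

**Step 9**
Reactants: 15; 16, methyltriphenylphosphonium bromide
Product: 17, 3,5-bis(tert-butyldimethylsilyloxy)styrene
Conditions: MePPh3Br, n-BuLi, THF, 0 °C; then 15, 0 °C → rt
Reagents that add atoms: MePPh3Br, C[P+](c1ccccc1)(c1ccccc1)c1ccccc1.[Br-] (delivers CH2)
Why: This is a Wittig methylenation, and pre-forming the ylide leaves no free base to attack the aryl silyl ethers.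

**Step 10**
Reactants: 12; 17
Product: 18, (2R,3R)-6-[(E)-3,5-bis(TBSO)styryl]-3-(3,5-dimethoxy-4-TIPSO-phenyl)-2-[(TIPSO)methyl]-2,3-dihydro-1,4-benzodioxine
Conditions: Pd2(dba)3 (2.5 mol %), [t-Bu3PH]BF4 (10 mol %), Cy2NMe, 1,4-dioxane, 90 °C
Reagents that add atoms: none beyond reactants 12 and 17
Why: This is a Mizoroki–Heck reaction in which the electron-rich phosphine activates the electron-rich ArBr, syn-insertion and syn-β-H elimination give the E-alkene, and the amine base spares the silyl ethers and both stereocentres.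

**Step 11**
Reactants: 18
Product: 19, 5-[(E)-2-[(2R,3R)-3-(4-hydroxy-3,5-dimethoxyphenyl)-2-(hydroxymethyl)-2,3-dihydro-1,4-benzodioxin-6-yl]ethenyl]benzene-1,3-diol
Conditions: TBAF/AcOH (1:1, 6 equiv), THF, 0 °C → rt
Reagents that add atoms: none
Why: This is a global fluoride desilylation of four Si–O bonds, buffered with AcOH to suppress phenoxide-triggered quinone-methide opening at C7', which in any case would re-close to the favoured trans isomer.

## Compound list
1 | 4-bromo-2-iodophenol | Oc1ccc(Br)cc1I | starting material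
2 | bromoacetic acid | OC(=O)CBr | starting material
3 | 2-(4-bromo-2-iodophenoxy)acetic acid | OC(=O)COc1ccc(Br)cc1I | intermediate
4 | (S)-4-benzyl-1,3-oxazolidin-2-one | O=C1N[C@@H](Cc2ccccc2)CO1 | starting material (auxiliary)
5 | (S)-4-benzyl-3-[(4-bromo-2-iodophenoxy)acetyl]oxazolidin-2-one | O=C1OC[C@H](Cc2ccccc2)N1C(=O)COc1ccc(Br)cc1I | intermediate
6 | syringaldehyde | COc1cc(C=O)cc(OC)c1O | starting material
7 | triisopropylsilyl chloride | CC(C)[Si](Cl)(C(C)C)C(C)C | starting material (reagent)
8 | 3,5-dimethoxy-4-(triisopropylsilyloxy)benzaldehyde | COc1cc(C=O)cc(OC)c1O[Si](C(C)C)(C(C)C)C(C)C | intermediate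
9 | (4S,2'S,3'R) Evans syn-aldol adduct | O=C1OC[C@H](Cc2ccccc2)N1C(=O)[C@@H](Oc1ccc(Br)cc1I)[C@H](O)c1cc(OC)c(O[Si](C(C)C)(C(C)C)C(C)C)c(OC)c1 | intermediate
10 | (1R,2R)-2-aryloxy-1-arylpropane-1,3-diol | OC[C@@H](Oc1ccc(Br)cc1I)[C@H](O)c1cc(OC)c(O[Si](C(C)C)(C(C)C)C(C)C)c(OC)c1 | intermediate
11 | (1R,2R) primary TIPS ether of 10 | CC(C)[Si](C(C)C)(C(C)C)OC[C@@H](Oc1ccc(Br)cc1I)[C@H](O)c1cc(OC)c(O[Si](C(C)C)(C(C)C)C(C)C)c(OC)c1 | intermediate
12 | (2R,3R)-6-bromo-trans-benzodioxane, bis-TIPS | CC(C)[Si](C(C)C)(C(C)C)OC[C@H]1Oc2ccc(Br)cc2O[C@@H]1c1cc(OC)c(O[Si](C(C)C)(C(C)C)C(C)C)c(OC)c1 | intermediate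
13 | 3,5-dihydroxybenzaldehyde | O=Cc1cc(O)cc(O)c1 | starting material
14 | tert-butyldimethylsilyl chloride | CC(C)(C)[Si](C)(C)Cl | starting material (reagent)
15 | 3,5-bis(TBSO)benzaldehyde | O=Cc1cc(O[Si](C)(C)C(C)(C)C)cc(O[Si](C)(C)C(C)(C)C)c1 | intermediate
16 | methyltriphenylphosphonium bromide | C[P+](c1ccccc1)(c1ccccc1)c1ccccc1.[Br-] | starting material (reagent)
17 | 3,5-bis(TBSO)styrene | C=Cc1cc(O[Si](C)(C)C(C)(C)C)cc(O[Si](C)(C)C(C)(C)C)c1 | intermediate
18 | tetrasilyl derivative of the target | CC(C)[Si](C(C)C)(C(C)C)OC[C@H]1Oc2ccc(/C=C/c3cc(O[Si](C)(C)C(C)(C)C)cc(O[Si](C)(C)C(C)(C)C)c3)cc2O[C@@H]1c1cc(OC)c(O[Si](C(C)C)(C(C)C)C(C)C)c(OC)c1 | intermediate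
19 | 5-[(E)-2-[(2R,3R)-3-(4-hydroxy-3,5-dimethoxyphenyl)-2-(hydroxymethyl)-2,3-dihydro-1,4-benzodioxin-6-yl]ethenyl]benzene-1,3-diol | COc1cc([C@H]2Oc3cc(/C=C/c4cc(O)cc(O)c4)ccc3O[C@@H]2CO)cc(OC)c1O | target

## Summary
Total steps: 11.
Longest linear sequence: 8 (Steps 1, 2, 4, 5, 6, 7, 10, 11).

Steps most likely to fail:
1. **Step 7, Cu ring closure.** The hindered secondary benzylic alkoxide may couple slowly, and deiodination or loss of β-aryloxide could compete.
   - Fallback: convert the C–I bond of 11 to a phenol by I-selective Miyaura borylation and H2O2 oxidation. Then close the ring at C7' by acid-promoted benzylic (SN1/quinone-methide-type) etherification, letting the fixed C8' centre steer to the thermodynamically preferred trans ring.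
2. **Step 4, Evans aldol.** The electron-rich aldehyde and bulky aryloxy enolate may give low conversion or low diastereoselectivity.
   - Fallback: drop the auxiliary and prepare the ethyl 2-(4-bromo-2-iodophenoxy)-3-aryl-3-oxopropanoate. Set both centres by Ru–TsDPEN transfer hydrogenation with dynamic kinetic resolution (syn-selective), then reduce with LiBH4 to reach 10.
3. **Step 10, Heck coupling.** The deactivated ArBr may react slowly, and styrene oligomerisation or branched (1,1-diaryl) regioisomer formation could compete.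
   - Fallback: convert 12 to the 6-carbaldehyde by Br/Li exchange and a DMF quench. Then form the E-alkene by Horner–Wadsworth–Emmons olefination with diethyl 3,5-bis(TBSO)benzylphosphonate.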